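**Plan**

- Ring numbering used here: C1(=O), C2(OMe), C3(OH), C4(=O), C5(CH3), C6(hexaprenyl). The retrosynthesis cuts C3–C4 and C1–C2 together (last step), then the C6–CH2 and C5–CH3 bonds, then the C12–C13 bond in the middle of the chain.
- Enabling feature: the 3-hydroxyquinone ring is the enol of a cyclohex-5-ene-1,2,4-trione. C2/C3 are therefore a methoxyacetyl unit (C3 the acyl carbon, C2 the enolisable CH2OMe carbon), and C4–C5=C6–C1 is a (Z)-4-oxobut-2-enoic acid. This acid is used as its 5-(phenylsulfonyl)furan-2(5H)-one, in which the sulfonyl carbon (future C4) is nucleophilic and the lactone carbonyl (future C1) electrophilic.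
- Forward: two farnesyl units are joined by allylic sulfone alkylation and taken to all-E hexaprenyl bromide. Methylcopper, a 4,4-diethoxybut-2-ynoate and this bromide give the tetrasubstituted enoate. Lactonisation and sulfinate exchange give the butenolide, and the quinone ring is closed last.
- Stereochemistry: the target has no stereocentre. The five E-olefins come from (2E,6E)-farnesol, (2E,6E)-farnesyl bromide and the E-selective SeO2 oxidation, and are carried through SN2 couplings. The ring olefin geometry comes from syn-carbocupration.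

Key step: step 12

Assumption: all-E hexaprenol is not taken as a catalogue chemical, so the C30 chain is built from two C15 units; 9, 18, 19 and 22 are racemic at a centre that does not survive into the target.

"Hexaprenyl" below means (2E,6E,10E,14E,18E)-3,7,11,15,19,23-hexamethyltetracosa-2,6,10,14,18,22-hexaen-1-yl.

**Route**

Step 1
Reactants: 1 (2E,6E)-farnesol
Product: 3 benzyl (2E,6E)-farnesyl ether, via sodium farnesoxide 2 (not isolated)
Conditions: NaH, THF, 0 °C; BnBr, Bu4NI (cat.), rt
Reagents that add atoms: benzyl bromide, BrCc1ccccc1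
Why: Williamson ether synthesis of the allylic alkoxide with benzyl bromide is reliable and leaves both E-olefins untouched; no stereocentre is formed.

Step 2
Reactants: 3 benzyl (2E,6E)-farnesyl ether
Product: 4 (2E,6E,10E)-12-(benzyloxy)-2,6,10-trimethyldodeca-2,6,10-trien-1-ol
Conditions: SeO2 (cat.), t-BuOOH, salicylic acid (cat.), CH2Cl2, 0 °C → rt
Reagents that add atoms: tert-butyl hydroperoxide, CC(C)(C)OO
Why: Riley-type allylic oxidation attacks the most electron-rich, terminal olefin and, through the ene/[2,3]-sigmatropic sequence, hydroxylates its E-methyl group, so the new allylic alcohol should have the E geometry.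

Step 3
Reactants: 4 (2E,6E,10E)-12-(benzyloxy)-2,6,10-trimethyldodeca-2,6,10-trien-1-ol
Product: 5 benzyl (2E,6E,10E)-12-bromo-3,7,11-trimethyldodeca-2,6,10-trienyl ether
Conditions: CBr4, PPh3, CH2Cl2, 0 °C
Reagents that add atoms: carbon tetrabromide, BrC(Br)(Br)Br
Why: Appel bromination of a primary allylic alcohol proceeds by SN2 displacement of the oxyphosphonium group under neutral conditions, so the E-olefins and the benzyl ether are kept.

Step 4
Reactants: 6 (2E,6E)-farnesyl bromide
Product: 7 (2E,6E)-farnesyl phenyl sulfone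
Conditions: PhSO2Na, DMF, rt
Reagents that add atoms: sodium benzenesulfinate, [Na+].[O-]S(=O)c1ccccc1
Why: S-alkylation of the sulfinate anion by the primary allylic bromide (SN2) should give the allylic sulfone with retention of the 2E geometry.

Step 5
Reactants: 7 (2E,6E)-farnesyl phenyl sulfone; 5 benzyl (2E,6E,10E)-12-bromo-3,7,11-trimethyldodeca-2,6,10-trienyl ether
Product: 9 benzyl (2E,6E,10E,14E,18E)-3,7,11,15,19,23-hexamethyl-13-(phenylsulfonyl)tetracosa-2,6,10,14,18,22-hexaenyl ether (racemic at C13), via lithiated sulfone 8 (not isolated)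
Conditions: n-BuLi, THF/DMPU, −78 °C; then 5, −78 → −20 °C
Reagents that add atoms: none
Why: Alkylation of the α-sulfonyl allyl carbanion at its α-carbon by the primary allylic bromide (SN2) is the standard head-to-tail prenyl coupling and keeps all olefin geometries; the new sulfone-bearing stereocentre forms as a racemate and is removed in step 6.

Step 6
Reactants: 9 benzyl C30 sulfone ether
Product: 10 all-E hexaprenol, (2E,6E,10E,14E,18E)-3,7,11,15,19,23-hexamethyltetracosa-2,6,10,14,18,22-hexaen-1-ol
Conditions: Li, EtNH2/THF, −78 °C; NH4Cl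
Reagents that add atoms: none
Why: Dissolving-metal (Benkeser-type) reduction cleaves both the allylic C–S bond and the benzylic C–O bond, and at −78 °C protonation of the allyl anion at the former sulfone carbon should keep the trisubstituted E-olefin in place; the stereocentre of 9 is destroyed.

Step 7
Reactants: 10 all-E hexaprenol
Product: 11 all-E hexaprenyl bromide
Conditions: PBr3, Et2O, 0 °C
Reagents that add atoms: phosphorus tribromide, BrP(Br)Br
Why: PBr3 converts primary allylic alcohols into bromides by SN2 attack of bromide on the phosphite ester at low temperature, without allylic transposition or E/Z isomerisation.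

Step 8
Reactants: 12 3,3-diethoxyprop-1-yne
Product: 14 methyl 4,4-diethoxybut-2-ynoate, via lithium acetylide 13 (not isolated)
Conditions: n-BuLi, THF, −78 °C; ClCO2Me, −78 → 0 °C
Reagents that add atoms: methyl chloroformate, COC(Cl)=O
Why: Deprotonation of the terminal alkyne and C-acylation of the lithium acetylide with a chloroformate is a standard ynoate synthesis; no stereocentre is formed.

Step 9
Reactants: 14 methyl 4,4-diethoxybut-2-ynoate; 11 all-E hexaprenyl bromide
Product: 16 methyl (2Z)-4,4-diethoxy-3-methyl-2-hexaprenylbut-2-enoate, via alkenylcopper 15 (not isolated)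
Conditions: MeMgBr, CuBr·SMe2, THF, −40 °C; 14, −78 °C; then 11, DMPU, −78 → −20 °C
Reagents that add atoms: methylmagnesium bromide, C[Mg]Br
Why: Syn-carbocupration (conjugate addition) of methylcopper places methyl on the β-carbon and copper on the α-carbon of the ynoate, and SN2 allylation of the alkenylcopper with retention should give the tetrasubstituted olefin with ester and acetal cis (2Z), while the five E-olefins of 11 are kept.

Step 10
Reactants: 16 methyl (2Z)-4,4-diethoxy-3-methyl-2-hexaprenylbut-2-enoate
Product: 18 5-hydroxy-4-methyl-3-hexaprenylfuran-2(5H)-one (racemic), via aldehyde ester 17 (not isolated)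
Conditions: 1 M HCl, THF, rt → 40 °C
Reagents that add atoms: water, O
Why: Acid-catalysed acetal hydrolysis frees the aldehyde cis to the ester, and its hydrate lactonises (intramolecular transesterification) to the γ-hydroxybutenolide; the new C5 stereocentre is racemic and is destroyed in step 12.

Step 11
Reactants: 18 5-hydroxy-4-methyl-3-hexaprenylfuran-2(5H)-one
Product: 19 4-methyl-3-hexaprenyl-5-(phenylsulfonyl)furan-2(5H)-one (racemic)
Conditions: PhSO2Na, AcOH/THF, 40 °C
Reagents that add atoms: sodium benzenesulfinate, [Na+].[O-]S(=O)c1ccccc1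
Why: Acid-mediated substitution of the lactol hydroxyl by benzenesulfinic acid through the acyloxycarbenium ion, the same S-alkylation that turns 3-hydroxyphthalide into 3-(phenylsulfonyl)phthalide, should give the sulfone; the C5 stereocentre stays racemic.

Step 12
Reactants: 19 4-methyl-3-hexaprenyl-5-(phenylsulfonyl)furan-2(5H)-one; 20 methoxyacetyl chloride
Product: 23 3-demethylubiquinone-6 (3-hydroxy-2-methoxy-5-methyl-6-hexaprenyl-1,4-benzoquinone), via lithium furanolate 21 (not isolated), via acyl ketone 22 (not isolated)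
Conditions: LiN(SiMe3)2 (1.05 equiv), THF, −78 °C; 20, −78 → −40 °C; LiN(SiMe3)2 (1.1 equiv), −78 °C → rt; aq. citric acid
Reagents that add atoms: none
Why: Proposed new method: the sulfonyl-stabilised furanolate 21 should be C-acylated at C5 by 20 to give 22, the second charge of base should enolise the CH2OMe ketone, and this enolate should add to the lactone carbonyl (Dieckmann), after which the oxygen bridge opens and benzenesulfinate leaves to give 3-methoxycyclohex-5-ene-1,2,4-trione, which enolises to 23. The closest known reaction type is the Hauser-Kraus annulation of 3-sulfonylphthalide anions, with a Claisen acylation in the place of the Michael addition; the acid chloride is used because acylation of so stabilised an anion by an ester would be reversible and uphill. The ring closes by a 6-(enolendo)-exo-trig attack of the enolate carbon on the lactone carbonyl and passes through the same 7-oxabicyclo[2.2.1]heptene alkoxide as the parent annulation. No stereocentre is formed and the racemic C5 of 19 is destroyed. The step needs one selectivity, the orientation of the OH/OMe pair relative to the methyl/hexaprenyl pair, and polarity secures it: the only carbanionic ring carbon, C5 next to C–CH3, can bond only to the acyl carbon that ends as C–OH, and the only electrophilic ring carbon, the lactone carbonyl next to C–hexaprenyl, only to the enolate carbon that carries OMe. Acylation at oxygen or at C3 gives isomers that cannot close a six-membered ring and should be able to return under the second base charge through loss of methoxyketene from their enolates, so only the C5 adduct is drained by the irreversible loss of sulfinate.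

**Compound list**

1 | (2E,6E)-farnesol | OC/C=C(\C)CC/C=C(\C)CCC=C(C)C | starting material
2 | sodium (2E,6E)-farnesoxide | [Na+].[O-]C/C=C(\C)CC/C=C(\C)CCC=C(C)C | intermediate
3 | benzyl (2E,6E)-farnesyl ether | c1ccccc1COC/C=C(\C)CC/C=C(\C)CCC=C(C)C | intermediate
4 | (2E,6E,10E)-12-(benzyloxy)-2,6,10-trimethyldodeca-2,6,10-trien-1-ol | c1ccccc1COC/C=C(\C)CC/C=C(\C)CC/C=C(\C)CO | intermediate
5 | benzyl (2E,6E,10E)-12-bromo-3,7,11-trimethyldodeca-2,6,10-trienyl ether | c1ccccc1COC/C=C(\C)CC/C=C(\C)CC/C=C(\C)CBr | intermediate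
6 | (2E,6E)-farnesyl bromide | BrC/C=C(\C)CC/C=C(\C)CCC=C(C)C | starting material
7 | (2E,6E)-farnesyl phenyl sulfone | O=S(=O)(c1ccccc1)C/C=C(\C)CC/C=C(\C)CCC=C(C)C | intermediate
8 | [(2E,6E)-1-lithio-3,7,11-trimethyldodeca-2,6,10-trienyl] phenyl sulfone | [Li]C(/C=C(\C)CC/C=C(\C)CCC=C(C)C)S(=O)(=O)c1ccccc1 | intermediate
9 | benzyl (2E,6E,10E,14E,18E)-3,7,11,15,19,23-hexamethyl-13-(phenylsulfonyl)tetracosa-2,6,10,14,18,22-hexaenyl ether (racemic) | c1ccccc1COC/C=C(\C)CC/C=C(\C)CC/C=C(\C)CC(S(=O)(=O)c1ccccc1)/C=C(\C)CC/C=C(\C)CCC=C(C)C | intermediate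
10 | all-E hexaprenol | OC/C=C(\C)CC/C=C(\C)CC/C=C(\C)CC/C=C(\C)CC/C=C(\C)CCC=C(C)C | intermediate
11 | all-E hexaprenyl bromide | BrC/C=C(\C)CC/C=C(\C)CC/C=C(\C)CC/C=C(\C)CC/C=C(\C)CCC=C(C)C | intermediate
12 | 3,3-diethoxyprop-1-yne | C#CC(OCC)OCC | starting material
13 | lithium 3,3-diethoxyprop-1-yn-1-ide | [Li]C#CC(OCC)OCC | intermediate
14 | methyl 4,4-diethoxybut-2-ynoate | COC(=O)C#CC(OCC)OCC | intermediate
15 | methyl (2E)-2-cuprio-4,4-diethoxy-3-methylbut-2-enoate (copper cis to the C3 methyl) | COC(=O)/C([Cu])=C(\C(OCC)OCC)C | intermediate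
16 | methyl (2Z)-4,4-diethoxy-3-methyl-2-hexaprenylbut-2-enoate | COC(=O)/C(C/C=C(\C)CC/C=C(\C)CC/C=C(\C)CC/C=C(\C)CC/C=C(\C)CCC=C(C)C)=C(\C(OCC)OCC)C | intermediate
17 | methyl (2Z)-3-methyl-4-oxo-2-hexaprenylbut-2-enoate | COC(=O)/C(C/C=C(\C)CC/C=C(\C)CC/C=C(\C)CC/C=C(\C)CC/C=C(\C)CCC=C(C)C)=C(\C=O)C | intermediate
18 | 5-hydroxy-4-methyl-3-hexaprenylfuran-2(5H)-one (racemic) | O=C1OC(O)C(C)=C1C/C=C(\C)CC/C=C(\C)CC/C=C(\C)CC/C=C(\C)CC/C=C(\C)CCC=C(C)C | intermediate
19 | 4-methyl-3-hexaprenyl-5-(phenylsulfonyl)furan-2(5H)-one (racemic) | O=C1OC(S(=O)(=O)c2ccccc2)C(C)=C1C/C=C(\C)CC/C=C(\C)CC/C=C(\C)CC/C=C(\C)CC/C=C(\C)CCC=C(C)C | intermediate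
20 | methoxyacetyl chloride | COCC(Cl)=O | starting material
21 | lithium 4-methyl-3-hexaprenyl-5-(phenylsulfonyl)furan-2-olate | [Li]Oc1oc(S(=O)(=O)c2ccccc2)c(C)c1C/C=C(\C)CC/C=C(\C)CC/C=C(\C)CC/C=C(\C)CC/C=C(\C)CCC=C(C)C | intermediate
22 | 5-(methoxyacetyl)-4-methyl-3-hexaprenyl-5-(phenylsulfonyl)furan-2(5H)-one (racemic) | COCC(=O)C1(S(=O)(=O)c2ccccc2)OC(=O)C(C/C=C(\C)CC/C=C(\C)CC/C=C(\C)CC/C=C(\C)CC/C=C(\C)CCC=C(C)C)=C1C | intermediate
23 | 3-demethylubiquinone-6 | COC1=C(O)C(=O)C(C)=C(C/C=C(\C)CC/C=C(\C)CC/C=C(\C)CC/C=C(\C)CC/C=C(\C)CCC=C(C)C)C1=O | target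

**Count and risks**

Total step count: 12. Longest linear sequence: 10 steps (steps 1, 2, 3, 5, 6, 7, 9, 10, 11, 12).

Steps most likely to fail:

1. Step 12. Acylation of the furanolate at oxygen or at C3 instead of C5 may not be corrected by the second base charge, or the base may cleave the acyl group or the lactone before the Dieckmann closure. The fallback sets out from 10 and returns at 23, and takes the ring from an arene by known reactions. Commercial 2,3,4-trimethoxy-6-methylbenzaldehyde is demethylated with BCl3 (CH2Cl2, 0 °C) only at the methoxy group ortho to the formyl group, to give 2-hydroxy-3,4-dimethoxy-6-methylbenzaldehyde F1. Dakin oxidation (H2O2, NaOH, then acid) gives 3,4-dimethoxy-6-methylbenzene-1,2-diol F2. Friedel-Crafts allylation of F2 with 10 (BF3·OEt2, dioxane, rt) at the only free ring position should give 3,4-dimethoxy-6-methyl-5-hexaprenylbenzene-1,2-diol F3, with possible partial loss of the 2E geometry. Oxidative demethylation with (NH4)2Ce(NO3)6 (tetravalent cerium) in MeCN/H2O at 0 °C should then give 23: the C1 hydroxyl and the para C4 methoxy become the two quinone carbonyls and the C2 hydroxyl stays as the 3-OH, so the oxygen pattern is fixed by the ortho-selective demethylation.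

2. Step 9. The α-cuprio enoate may lose its olefin geometry through the allenoate form before it is trapped, and the allylic bromide may be attacked in the SN2′ sense. The fallback sets out from 11 and returns at 18, and replaces carbocupration by enolate alkylation. C-alkylation of commercial methyl 4,4-dimethoxy-3-oxobutanoate with 11 (K2CO3, acetone, reflux) gives methyl 4,4-dimethoxy-3-oxo-2-hexaprenylbutanoate F4. Non-chelating enol phosphorylation (ClP(O)(OEt)2, Et3N, DMAP cat., DMPU) should favour the enol phosphate with the phosphate trans to the ester, methyl (2E)-3-(diethoxyphosphoryloxy)-4,4-dimethoxy-2-hexaprenylbut-2-enoate F5. Me2CuLi (Et2O, −78 °C) replaces the phosphate by methyl with retention to give methyl (2Z)-4,4-dimethoxy-3-methyl-2-hexaprenylbut-2-enoate F6, which under the conditions of step 10 should give 18.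

3. Step 11. Acid-promoted cyclisation or hydration of the polyene chain, or conjugate addition of sulfinic acid to the butenolide, may compete with substitution at C5. The fallback sets out from 18 and returns at 19, and forms the C–S bond at the sulfide level. Thioacetalisation with PhSH (BF3·OEt2 cat., CH2Cl2, 0 °C) gives 4-methyl-3-hexaprenyl-5-(phenylsulfanyl)furan-2(5H)-one F7. S-oxidation with H2O2 and (NH4)6Mo7O24·4H2O (cat.) in EtOH at 0 °C, a system that leaves trisubstituted olefins untouched, should give 19.

**Further compounds**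

F1 | step 12 | 2-hydroxy-3,4-dimethoxy-6-methylbenzaldehyde | O=Cc1c(C)cc(OC)c(OC)c1O
F2 | step 12 | 3,4-dimethoxy-6-methylbenzene-1,2-diol | Oc1c(C)cc(OC)c(OC)c1O
F3 | step 12 | 3,4-dimethoxy-6-methyl-5-hexaprenylbenzene-1,2-diol | Oc1c(C)c(C/C=C(\C)CC/C=C(\C)CC/C=C(\C)CC/C=C(\C)CC/C=C(\C)CCC=C(C)C)c(OC)c(OC)c1O
F4 | step 9 | methyl 4,4-dimethoxy-3-oxo-2-hexaprenylbutanoate (racemic) | COC(=O)C(C/C=C(\C)CC/C=C(\C)CC/C=C(\C)CC/C=C(\C)CC/C=C(\C)CCC=C(C)C)C(=O)C(OC)OC
F5 | step 9 | methyl (2E)-3-(diethoxyphosphoryloxy)-4,4-dimethoxy-2-hexaprenylbut-2-enoate | COC(=O)/C(C/C=C(\C)CC/C=C(\C)CC/C=C(\C)CC/C=C(\C)CC/C=C(\C)CCC=C(C)C)=C(\C(OC)OC)OP(=O)(OCC)OCC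
F6 | step 9 | methyl (2Z)-4,4-dimethoxy-3-methyl-2-hexaprenylbut-2-enoate | COC(=O)/C(C/C=C(\C)CC/C=C(\C)CC/C=C(\C)CC/C=C(\C)CC/C=C(\C)CCC=C(C)C)=C(\C(OC)OC)C
F7 | step 11 | 4-methyl-3-hexaprenyl-5-(phenylsulfanyl)furan-2(5H)-one (racemic) | O=C1OC(Sc2ccccc2)C(C)=C1C/C=C(\C)CC/C=C(\C)CC/C=C(\C)CC/C=C(\C)CC/C=C(\C)CCC=C(C)C
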